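A charge of 50 µM of precatalyst stands in the winter, spring and dawn runs, and their target curves start flat and then bend upward.

common to all: precatalyst 50 µM
- winter: substrate 0.050 M; coupling partner 0.063 M; temperature 69 °C; run made earlier
- spring: substrate 0.050 M; coupling partner 0.099 M; temperature 77 °C; run made earlier
- dawn: substrate 0.10 M; coupling partner 0.045 M; temperature 69 °C; run made earlier
- birch: substrate 0.050 M; coupling partner 0.0450 M; at 65 °C until 5.0 h, from then on at 80 °C; time 25 h
- cedar: substrate 0.050 M; coupling partner 0.0450 M; temperature 65 °C; time 25 h
- maple: substrate 0.050 M; coupling partner 0.0450 M; temperature 80 °C; time 25 h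

- winter (time / h: target / %, substrate / %): 2.00: 0, 99.9; 4.00: 1.1, 98.2; 6.00: 2.7, 97.2; 8.00: 4.5, 94.8; 10.0: 7.5, 92.0; 12.0: 9.7, 89.1; 15.0: 13.7, 84.7
- spring (time / h: target / %, substrate / %): 1.00: 0.4, 99.1; 2.00: 1.1, 98.7; 3.00: 3.8, 96.2; 4.00: 5.0, 94.2; 6.00: 10.0, 89.4; 8.00: 15.0, 82.7
- dawn (time / h: target / %, substrate / %): 1.33: 0.1, 99.7; 2.50: 0.7, 99.9; 4.00: 1.4, 98.9; 8.00: 3.5, 96.6; 15.0: 9.5, 88.2

(readings scatter by 0.3 percentage points)

* the flask that comes out highest in amount of target, in percent of the substrate charged, or "all alike" when all lie within 1.5 percentage points (birch / cedar / maple / all alike)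
* target at the end, in percent of the substrate charged, birch
* target at the end, in percent of the substrate charged, cedar
* target at the end, in percent of the substrate charged, maple

The count used here is the logarithmic conversion, the natural logarithm of substrate charged over substrate left. Taken as growing with partner concentration and squared time, it gives each run an early time, the time at which that climb, scaled to a partner charge of 0.0450 M, brings the logarithmic conversion to one: 41.0 h in winter and 43.0 h in dawn, both read at 8.00 h, with 0.10 M of substrate in dawn instead of 0.050 M. These readings agree within their scatter, so the percentage converted reads as independent of the substrate charge and the waking as proportional to partner.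

Spring at 77 °C gives 24.3 h. A straight logarithmic line through the two temperatures gives 19.9 h at 80 °C and 53.2 h at 65 °C. The late slope of spring, 0.0390 h⁻¹, serves as the plateau slope. Maple then has 7.75 h as its waking time: the plateau slope divided by the early climb of the slope, the time that climb needs to reach the plateau.

Two extreme maples can be solved in the head. A catalyst asleep for the waking time and then awake at once gives an induction period of the full waking time and leaves 51.0% substrate. A catalyst climbing steadily at its first pace loses half that time and leaves 43.9%. At that one slope the reckoned maple lies between the two, since its waking starts at that pace and then slows, and 25 h is longer than the waking time; the slope is read from spring, so this is an estimate of the delay and not a bound on the flask.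

Spring turned 86.7% of the substrate lost into target, so maple should give 42.4% to 48.7%. Cedar has a waking time of 55.1 h, longer than its run, so it stays on the early climb and should give about 17.2%. Birch, 9.07% awake at the change by that climb, should give 34.4% to 41.1%.

The forecast, with a plateau “only weakly temperature dependent”, names maple and gives 23% for birch, 14% for cedar and 26% for maple, so the reckoning here stands higher for maple and higher for birch.

Maple comes out highest at 42.5%, with birch at 37.7% and cedar at 15.3%.

    coupling partner + precatalyst → free catalyst + spent reagent (k = 3.10 M⁻¹ h⁻¹, Ea = 93.0 kJ mol⁻¹)
    substrate + target → side product (k = 0.600 M⁻¹ h⁻¹, Ea = 73.0 kJ mol⁻¹)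
    coupling partner + catalyst intermediate B → catalyst intermediate C (k = 2.40 × 10⁵ M⁻¹ h⁻¹, Ea = 41.0 kJ mol⁻¹)
    substrate + free catalyst ⇌ catalyst intermediate A (K = 51.0 M⁻¹, k = 960 M⁻¹ h⁻¹, Ea = 44.0 kJ mol⁻¹, ΔH = −40.0 kJ mol⁻¹)
    catalyst intermediate C → free catalyst + target (k = 8100 h⁻¹, Ea = 82.0 kJ mol⁻¹)
    catalyst intermediate A → catalyst intermediate B (k = 1300 h⁻¹, Ea = 79.0 kJ mol⁻¹)
    (constants at 80 °C)

Maple's substrate ends at 38.6%, lower than the reckoned range, and its precatalyst at 7.99% of its charge, against 3.97% from the waking time. At 25.0 h in maple, the forward step of substrate onto free catalyst uses substrate 3.4 times as fast as the conversion of substrate and target. Side product there stands at 18.8%. The neighbour of maple charged with 0.030 M of substrate has the same waking time of 7.75 h by this rule, and it ends with 5.55% of its precatalyst and 40% of its substrate.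

(All runs stem from a simulated flask from invented constants; noise was put on by code.)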